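**Retrosynthetic overview**

1. The C6–O ester (acid 26) and the C11=C13 methylene are added last to the tricyclic core 18.
2. Key disconnection C3–C4: C3 is the oxygen-bearing β-carbon of the furanone enone (O–C3=C2–C1=O) and lies across the ring from the C10 oxygen. Opening C3–O gives a C2≡C3 ynone with a free C10–OH, so the bond becomes an sp–sp2 bond between a terminal alkyne (C3–H) and the (Z)-vinyl iodide (C4–I).
3. One operation: Sonogashira coupling closes the 10-membered carbocycle (C1–C10), then transannular addition of O10 to C3 stitches the 3(2H)-furanone ring (O, C10, C1, C2, C3).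
4. Precursor 16 by a lactone relay: O8 is first captured as a γ-lactone on C1 (citramalic dioxolanone), released by acetylide addition (C1–C2), then re-closed on C12. C6/C7 come from a syn boron aldol with (Z)-3-iodobut-2-enal, C8 from a 1,3-syn reduction, C10 from (R)-citramalic acid.
5. Ring order: C1–O8 γ-lactone (temporary) → C12–O8 γ-lactone → 10-membered carbocycle → furanone (same step); the oxirane acid is made separately.

Key step: step 10

Remark: C-numbers are germacrane numbers of the target (C1–C10 carbocycle, C11–C13 lactone arm, C14 on C10, C15 on C4) and are used for all intermediates. The ester is taken as drawn, (2S,3R)-2,3-dimethyloxirane-2-carboxylate (cis methyl groups). Transient centres (C11 in 20, 21, F3–F5; C1 in F1, F2) are not controlled and are written without configuration. Compounds 1, 4, 6 and 24 are assumed to be purchased.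

**Step 1**
Reactants: 1 but-2-yn-1-ol
Product: 2 (2Z)-3-iodobut-2-en-1-ol
Conditions: NaAlH2(OCH2CH2OMe)2, THF, 0 °C to rt; then I2, −78 °C
Reagents that add atoms: iodine, II
Why: Hydroxyl-directed trans-hydroalumination of the propargylic alcohol places aluminium on the distal carbon, and iodinolysis with retention should give the (Z)-vinyl iodide with iodine cis to the carbinol carbon.

**Step 2**
Reactants: 2 (2Z)-3-iodobut-2-en-1-ol
Product: 3 (2Z)-3-iodobut-2-enal
Conditions: MnO2, CH2Cl2, rt, dark; used at once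
Reagents that add atoms: none
Why: Allylic oxidation with MnO2 is neutral and should leave the Z geometry intact.

**Step 3**
Reactants: 4 (R)-citramalic acid [(2R)-2-hydroxy-2-methylbutanedioic acid]
Product: 5 2-[(4R)-2,2,4-trimethyl-5-oxo-1,3-dioxolan-4-yl]acetic acid
Conditions: 2,2-dimethoxypropane, TsOH·H2O (cat.), acetone, rt
Reagents that add atoms: 2,2-dimethoxypropane, COC(C)(C)OC
Why: Acetonide (1,3-dioxolan-4-one) formation of the α-hydroxy acid differentiates the two carboxyl groups (C1 masked, C8 free); the C10 stereocentre is not involved.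

**Step 4**
Reactants: 5 dioxolanone acid; 6 tert-butyl 3-bromopropanoate
Product: 9 tert-butyl 4-oxo-5-[(4R)-2,2,4-trimethyl-5-oxo-1,3-dioxolan-4-yl]pentanoate, via acid chloride 7 (not isolated), via organozinc bromide 8 (not isolated)
Conditions: 5, (COCl)2, DMF (cat.), CH2Cl2, 0 °C to rt, evaporate; 6, Zn dust, LiCl, THF, 40 °C; then both, Pd(PPh3)4 (cat.), THF, 0 °C to rt
Reagents that add atoms: none
Why: Negishi-type acylation: the zinc homoenolate couples with the acid chloride under zerovalent-palladium catalysis and tolerates the dioxolanone and the tert-butyl ester, so the C8 ketone should form without over-addition.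

**Step 5**
Reactants: 9 keto ester; 3 (2Z)-3-iodobut-2-enal
Product: 11 tert-butyl (3S,4S,5Z)-4-hydroxy-6-iodo-3-{[(4R)-2,2,4-trimethyl-5-oxo-1,3-dioxolan-4-yl]acetyl}hept-5-enoate, via boron enolate 10 (not isolated)
Conditions: (−)-Ipc2BOTf, iPr2NEt, CH2Cl2, −78 °C; then 3, −78 to −20 °C; H2O2, MeOH, pH 7 buffer, 0 °C
Reagents that add atoms: none
Why: Boron aldol: the bulky boron triflate should enolise the less hindered C7 methylene to the Z-enolate, whose closed chair (Zimmerman–Traxler) transition state gives the 6,7-syn adduct, and the Ipc ligands (from (+)-α-pinene) are expected to direct attack to the Si face of the aldehyde, setting C6 and C7 as required.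

**Step 6**
Reactants: 11 syn-aldol adduct
Product: 13 tert-butyl (3S,4S,5Z)-4-hydroxy-3-[(2S,4R)-4-hydroxy-4-methyl-5-oxooxolan-2-yl]-6-iodohept-5-enoate, via syn-1,3-diol 12 (not isolated)
Conditions: Et2BOMe, THF/MeOH, −78 °C; NaBH4, −78 °C; AcOH, then MeOH co-evaporation; then DBU (cat.), CH2Cl2, 0 °C
Reagents that add atoms: none
Why: Narasaka–Prasad reduction: hydride adds to the boron chelate of the β-hydroxy ketone to give the 6,8-syn diol (C8 set by C6), and only the C8 hydroxyl can reach the dioxolanone carbonyl C1 through a 5-membered transition state, so transesterification with loss of acetone lactonises O8 selectively while O6 stays free and the tert-butyl ester stays open.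

**Step 7**
Reactants: 13 hydroxy lactone
Product: 14 O6-triisopropylsilyl, O10-trimethylsilyl bis-silyl ether of 13 (configuration unchanged)
Conditions: TIPSOTf, 2,6-lutidine, CH2Cl2, −78 to 0 °C; then TMSOTf, 0 °C
Reagents that add atoms: triisopropylsilyl triflate, CC(C)[Si](OS(=O)(=O)C(F)(F)F)(C(C)C)C(C)C; trimethylsilyl triflate, C[Si](C)(C)OS(=O)(=O)C(F)(F)F
Why: Silylation: the bulky TIPS triflate should take only the secondary C6 hydroxyl, after which TMS triflate caps the tertiary C10 hydroxyl.

**Step 8**
Reactants: 14 bis-silyl lactone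
Product: 15 open-chain γ-hydroxy ynone (C8–OH, C1 ketone carrying the ethynyl group C2≡C3–H; silyl ethers and tert-butyl ester unchanged; in equilibrium with its cyclic hemiketal)
Conditions: acetylene, n-BuLi, THF, −78 °C; then 14, −78 °C; AcOH, −78 °C
Reagents that add atoms: lithium acetylide, [Li]C#C (from acetylene, C#C)
Why: Addition of an alkynyllithium to a lactone: the tetrahedral lithium hemiketal is stable at −78 °C, so a single addition should give the ynone (C1–C2 bond) and release O8, while the tert-butyl ester does not react.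

**Step 9**
Reactants: 15 γ-hydroxy ynone
Product: 16 (4R,5S)-5-[(2R)-2-hydroxy-2-methyl-3-oxopent-4-yn-1-yl]-4-{(1S,2Z)-3-iodo-1-[(triisopropylsilyl)oxy]but-2-en-1-yl}oxolan-2-one
Conditions: TFA, CH2Cl2, 0 °C to rt
Reagents that add atoms: none
Why: Acidolysis of the tert-butyl ester and the TMS ether followed by acid-catalysed γ-lactonisation: O8 is the only free hydroxyl that can form a 5-membered lactone with C12 (O6 is silylated), so the trans-disubstituted lactone should form with retention at C8.

**Step 10**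
Reactants: 16 hydroxy ynone vinyl iodide
Product: 18 tricyclic furanone (11,13-dihydro 6-O-TIPS core of the target), via macrocyclic ynone 17 (not isolated)
Conditions: Pd(PPh3)4 (10 mol%), CuI (20 mol%), iPr2NEt, degassed THF, 16 added by syringe pump to 1 mM, rt; then DBU (0.2 equiv), rt
Reagents that add atoms: none
Why: Zerovalent palladium inserts into the C4–I bond with retention, the terminal ynone forms its copper acetylide at C3, and transmetalation and reductive elimination make the C3–C4 bond, closing the 10-membered carbocycle C1–C10 as a cis-enynone by sp–sp2 cross-coupling (closest known reaction types: domino Sonogashira coupling/5-endo-dig heteroannulation and base-mediated cyclisation of α'-hydroxy ynones to 3(2H)-furanones). In cyclic ynone 17 the C10 hydroxyl sits across the ring from C3, so DBU-promoted transannular conjugate addition (5-endo-dig oxa-Michael) and protonation at C2 should close the furanone ring O–C10–C1–C2–C3, which is also the 9-membered oxa-bridge, and release the alkyne strain. No stereocentre is created; the C4=C5 geometry is that of the vinyl iodide and C6, C7, C8 and C10 are untouched. The step needs ring closure to beat oligomerisation, which high dilution, the cis C4=C5 bond and the trans-fused lactone turn should secure, and C–C coupling to precede O-cyclisation, which is expected because the copper acetylide is not a Michael acceptor and DBU is added only after the coupling. Two competing paths are designed out: the lactone has no exocyclic methylene yet (no intramolecular Heck reaction), and O6 is silylated, so the Z-enynol cannot collapse to a furan.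

**Step 11**
Reactants: 18 tricyclic furanone
Product: 22 6-O-TIPS ether of the 6-deacyl target (α-methylene lactone), via lithium enolate 19 (not isolated), via Mannich base 20 (not isolated), via ammonium iodide 21 (not isolated)
Conditions: LiN(SiMe3)2, THF, −78 °C; Me2N=CH2 iodide (Eschenmoser's salt), −78 to 0 °C; then MeI, MeOH, rt; then NaHCO3, CH2Cl2/H2O, rt
Reagents that add atoms: Eschenmoser's salt, C=[N+](C)C.[I-]
Why: α-Methylenation of a lactone by Mannich reaction of the kinetic lithium enolate, N-methylation and E1cB elimination; the exposed C11 methylene should be deprotonated faster than the buried C6 position of the strained dienone.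

**Step 12**
Reactants: 22 silyl ether
Product: 23 6-deacyl target (free C6–OH)
Conditions: HF·pyridine, pyridine, THF, 0 °C to rt
Reagents that add atoms: none
Why: Fluoride-mediated desilylation under buffered, weakly acidic conditions should spare the α-methylene lactone and the furanone.

**Step 13**
Reactants: 24 (2E)-2-methylbut-2-en-1-ol
Product: 25 [(2R,3R)-2,3-dimethyloxiran-2-yl]methanol
Conditions: Ti(OiPr)4 (cat.), D-(−)-diisopropyl tartrate (cat.), t-BuOOH, 4 Å molecular sieves, CH2Cl2, −20 °C
Reagents that add atoms: tert-butyl hydroperoxide, CC(C)(C)OO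
Why: Sharpless asymmetric epoxidation: the titanium–D-(−)-tartrate complex delivers oxygen to one face of the allylic alcohol, which for this E-alkene should give the (2R,3R)-epoxy alcohol (both oxirane centres set here, methyl groups cis).

**Step 14**
Reactants: 25 epoxy alcohol
Product: 26 (2S,3R)-2,3-dimethyloxirane-2-carboxylic acid
Conditions: RuCl3·xH2O (cat.), NaIO4, MeCN/EtOAc/H2O, 0 °C to rt
Reagents that add atoms: water, O; sodium periodate, [Na+].[O-]I(=O)(=O)=O
Why: RuO4-catalysed oxidation of the primary alcohol to the acid leaves the oxirane untouched; the descriptor at C2 changes only because the CIP priorities change.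

**Step 15**
Reactants: 23 6-deacyl target; 26 oxirane acid
Product: 28 target CNP0258430.2, via mixed anhydride 27 (not isolated)
Conditions: 26, 2,4,6-trichlorobenzoyl chloride, Et3N, toluene, rt; then 23, DMAP, toluene, rt
Reagents that add atoms: none
Why: Yamaguchi esterification acylates the hindered allylic C6 hydroxyl with retention at C6 and without touching the oxirane or the α-methylene lactone.

**Compound list**

1 | but-2-yn-1-ol | CC#CCO | starting material
2 | (2Z)-3-iodobut-2-en-1-ol | OC/C=C(/C)I | intermediate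
3 | (2Z)-3-iodobut-2-enal | O=C/C=C(/C)I | intermediate
4 | (R)-citramalic acid, (2R)-2-hydroxy-2-methylbutanedioic acid | C[C@@](O)(CC(=O)O)C(=O)O | starting material
5 | 2-[(4R)-2,2,4-trimethyl-5-oxo-1,3-dioxolan-4-yl]acetic acid | OC(=O)C[C@@]1(C)OC(C)(C)OC1=O | intermediate
6 | tert-butyl 3-bromopropanoate | CC(C)(C)OC(=O)CCBr | starting material
7 | [(4R)-2,2,4-trimethyl-5-oxo-1,3-dioxolan-4-yl]acetyl chloride | ClC(=O)C[C@@]1(C)OC(C)(C)OC1=O | intermediate (not isolated)
8 | [3-(tert-butoxy)-3-oxopropyl]zinc bromide | CC(C)(C)OC(=O)CC[Zn]Br | intermediate (not isolated)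
9 | tert-butyl 4-oxo-5-[(4R)-2,2,4-trimethyl-5-oxo-1,3-dioxolan-4-yl]pentanoate | CC(C)(C)OC(=O)CCC(=O)C[C@@]1(C)OC(C)(C)OC1=O | intermediate
10 | (Z)-diisopinocampheylboron enolate of 9 (C7=C8, O–B on C8) | CC(C)(C)OC(=O)C/C=C(\OB([C@@H]1C[C@@H]2C[C@H]([C@H]1C)C2(C)C)[C@@H]1C[C@@H]2C[C@H]([C@H]1C)C2(C)C)C[C@@]1(C)OC(C)(C)OC1=O | intermediate (not isolated)
11 | tert-butyl (3S,4S,5Z)-4-hydroxy-6-iodo-3-{[(4R)-2,2,4-trimethyl-5-oxo-1,3-dioxolan-4-yl]acetyl}hept-5-enoate (6,7-syn aldol) | CC(C)(C)OC(=O)C[C@@H]([C@H](O)/C=C(/C)I)C(=O)C[C@@]1(C)OC(C)(C)OC1=O | intermediate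
12 | 6,8-syn diol from 11 (C8 ketone reduced, dioxolanone intact) | CC(C)(C)OC(=O)C[C@@H]([C@H](O)/C=C(/C)I)[C@@H](O)C[C@@]1(C)OC(C)(C)OC1=O | intermediate (not isolated)
13 | tert-butyl (3S,4S,5Z)-4-hydroxy-3-[(2S,4R)-4-hydroxy-4-methyl-5-oxooxolan-2-yl]-6-iodohept-5-enoate | CC(C)(C)OC(=O)C[C@@H]([C@H](O)/C=C(/C)I)[C@@H]1C[C@@](C)(O)C(=O)O1 | intermediate
14 | O6-TIPS, O10-TMS bis-silyl ether of 13 | CC(C)(C)OC(=O)C[C@@H]([C@H](O[Si](C(C)C)(C(C)C)C(C)C)/C=C(/C)I)[C@@H]1C[C@@](C)(O[Si](C)(C)C)C(=O)O1 | intermediate
15 | open-chain γ-hydroxy ynone (C8–OH, C1(=O)–C≡CH, O6-TIPS, O10-TMS, tert-butyl ester) | CC(C)(C)OC(=O)C[C@@H]([C@H](O[Si](C(C)C)(C(C)C)C(C)C)/C=C(/C)I)[C@@H](O)C[C@@](C)(O[Si](C)(C)C)C(=O)C#C | intermediate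
16 | (4R,5S)-5-[(2R)-2-hydroxy-2-methyl-3-oxopent-4-yn-1-yl]-4-{(1S,2Z)-3-iodo-1-[(triisopropylsilyl)oxy]but-2-en-1-yl}oxolan-2-one | O=C1C[C@@H]([C@H](O[Si](C(C)C)(C(C)C)C(C)C)/C=C(/C)I)[C@H](C[C@@](C)(O)C(=O)C#C)O1 | intermediate
17 | macrocyclic ynone: 10-membered carbocycle with C1 ketone, C2≡C3, (4Z)-alkene, C6–OTIPS, C10–OH, trans-fused 12,8-lactone | C1C(=O)O[C@H]2C[C@@](C)(O)C(=O)C#C/C(C)=C\[C@@H](O[Si](C(C)C)(C(C)C)C(C)C)[C@H]12 | intermediate (not isolated)
18 | tricyclic furanone: 11,13-dihydro 6-O-TIPS core (3,10-epoxy-1-oxo-2,4Z-diene, 12,8-lactone) | C1C(=O)O[C@H]2C[C@@]3(C)OC(=CC3=O)/C(C)=C\[C@@H](O[Si](C(C)C)(C(C)C)C(C)C)[C@H]12 | intermediate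
19 | lithium enolate of lactone 18 (C11=C12–OLi) | C1=C(O[Li])O[C@H]2C[C@@]3(C)OC(=CC3=O)/C(C)=C\[C@@H](O[Si](C(C)C)(C(C)C)C(C)C)[C@H]12 | intermediate (not isolated)
20 | Mannich base: 18 with CH2NMe2 on C11 | CN(C)CC1C(=O)O[C@H]2C[C@@]3(C)OC(=CC3=O)/C(C)=C\[C@@H](O[Si](C(C)C)(C(C)C)C(C)C)[C@H]12 | intermediate (not isolated)
21 | trimethylammonium iodide of 20 | C[N+](C)(C)CC1C(=O)O[C@H]2C[C@@]3(C)OC(=CC3=O)/C(C)=C\[C@@H](O[Si](C(C)C)(C(C)C)C(C)C)[C@H]12.[I-] | intermediate (not isolated)
22 | 6-O-TIPS ether of the 6-deacyl target (α-methylene lactone) | C=C1C(=O)O[C@H]2C[C@@]3(C)OC(=CC3=O)/C(C)=C\[C@@H](O[Si](C(C)C)(C(C)C)C(C)C)[C@H]12 | intermediate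
23 | 6-deacyl target (C6–OH; 6R,7S,8S,10R) | C=C1C(=O)O[C@H]2C[C@@]3(C)OC(=CC3=O)/C(C)=C\[C@@H](O)[C@H]12 | intermediate
24 | (2E)-2-methylbut-2-en-1-ol | C/C=C(C)/CO | starting material
25 | [(2R,3R)-2,3-dimethyloxiran-2-yl]methanol | OC[C@@]1(C)O[C@@H]1C | intermediate
26 | (2S,3R)-2,3-dimethyloxirane-2-carboxylic acid | OC(=O)[C@@]1(C)O[C@@H]1C | intermediate
27 | mixed anhydride of 26 with 2,4,6-trichlorobenzoic acid | O=C(OC(=O)[C@@]1(C)O[C@@H]1C)c1c(Cl)cc(Cl)cc1Cl | intermediate (not isolated)
28 | CNP0258430.2: (2S,3R)-2,3-dimethyloxirane-2-carboxylate of 23 at O6 | C=C1C(=O)O[C@H]2C[C@@]3(C)OC(=CC3=O)/C(C)=C\[C@@H](OC(=O)[C@@]3(C)O[C@@H]3C)[C@H]12 | target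

**Totals**

Total step count: 15.
Longest linear sequence: 11 steps (steps 3–12 and 15, from (R)-citramalic acid 4).

**Steps most likely to fail**

1. Step 10. Intermolecular coupling (oligomerisation) may outrun ring closure, and the terminal ynone may be lost by amine addition or by O-cyclisation before the C–C bond forms. Fallback, from 16 back to 17/18: Luche reduction of 16 (NaBH4, CeCl3·7H2O, MeOH, −78 °C) should give the propargylic diol F1. Sonogashira macrocyclisation of this robust alkynol (Pd(PPh3)4, CuI, iPr2NEt, THF, high dilution) should give the cyclic enyne diol F2. MnO2 in CH2Cl2 then oxidises only the secondary propargylic alcohol and regenerates macrocyclic ynone 17, which DBU closes to 18. This moves the coupling to the alcohol oxidation level and makes the transannular closure a separate, oxidation-triggered event.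

2. Step 11. Extended enolisation of the dienone at C6, or base attack on the furanone, may compete with kinetic enolisation of the lactone. Fallback, from 14 back to 20: the aminomethyl group is installed before any ynone or furanone exists. LiN(iPr)2 and Eschenmoser's salt on the tert-butyl ester of 14 should give the Mannich ester F3. Lithium acetylide addition as in step 8 gives the amino hydroxy ynone F4, and TFA as in step 9 gives the amino lactone ynone F5. The step 10 conditions on F5 then deliver Mannich base 20 directly, and MeI/NaHCO3 completes the route to 22. The amine-masked methylene cannot undergo a Heck reaction during the palladium step.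

3. Step 8. The tetrahedral adduct may collapse before the quench, leading to a second acetylide addition, and silyl migration to O8 may interfere. Fallback, from 14 back to 16: lactone aminolysis with MeNHOMe·HCl and AlMe3 in CH2Cl2 should give the hydroxy Weinreb amide F6. Silylation of O8 (Et3SiCl, imidazole) gives the triethylsilyl ether F7. HC≡CMgBr in THF at 0 °C should stop at the ketone because of the chelated Weinreb adduct, giving the ynone F8. TFA then removes the TES, TMS and tert-butyl groups and lactonises to 16.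

**Further compounds**

F1 | step 10 | propargylic diol from 16 (C1 carbinol, both epimers) | O=C1C[C@@H]([C@H](O[Si](C(C)C)(C(C)C)C(C)C)/C=C(/C)I)[C@H](C[C@@](C)(O)C(O)C#C)O1
F2 | step 10 | cyclic enyne diol (10-membered ring, C1 carbinol, C10–OH) | C1C(=O)O[C@H]2C[C@@](C)(O)C(O)C#C/C(C)=C\[C@@H](O[Si](C(C)C)(C(C)C)C(C)C)[C@H]12
F3 | step 11 | Mannich ester: 14 with CH2NMe2 on C11 | CC(C)(C)OC(=O)C(CN(C)C)[C@@H]([C@H](O[Si](C(C)C)(C(C)C)C(C)C)/C=C(/C)I)[C@@H]1C[C@@](C)(O[Si](C)(C)C)C(=O)O1
F4 | step 11 | amino hydroxy ynone: 15 with CH2NMe2 on C11 | CC(C)(C)OC(=O)C(CN(C)C)[C@@H]([C@H](O[Si](C(C)C)(C(C)C)C(C)C)/C=C(/C)I)[C@@H](O)C[C@@](C)(O[Si](C)(C)C)C(=O)C#C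
F5 | step 11 | amino lactone ynone: 16 with CH2NMe2 on C11 | CN(C)CC1C(=O)O[C@@H](C[C@@](C)(O)C(=O)C#C)[C@@H]1[C@H](O[Si](C(C)C)(C(C)C)C(C)C)/C=C(/C)I
F6 | step 8 | hydroxy Weinreb amide (C1 N-methoxy-N-methylamide, C8–OH) | CC(C)(C)OC(=O)C[C@@H]([C@H](O[Si](C(C)C)(C(C)C)C(C)C)/C=C(/C)I)[C@@H](O)C[C@@](C)(O[Si](C)(C)C)C(=O)N(C)OC
F7 | step 8 | O8-triethylsilyl ether of F6 | CC(C)(C)OC(=O)C[C@@H]([C@H](O[Si](C(C)C)(C(C)C)C(C)C)/C=C(/C)I)[C@@H](O[Si](CC)(CC)CC)C[C@@](C)(O[Si](C)(C)C)C(=O)N(C)OC
F8 | step 8 | ynone with O8-TES, O10-TMS, O6-TIPS, tert-butyl ester | CC(C)(C)OC(=O)C[C@@H]([C@H](O[Si](C(C)C)(C(C)C)C(C)C)/C=C(/C)I)[C@@H](O[Si](CC)(CC)CC)C[C@@](C)(O[Si](C)(C)C)C(=O)C#C
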